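Ring A (C1 ketone, C2–CH3, C3, oxygenated C4, fusion carbons C5 and C6, C7) carries the sequence C7–C1(=O)–C2=C3–C4–O. This sequence is the five-carbon face of a 3-oxidopyrylium once the C4 oxygen is also tied to C7. The route therefore disconnects C4–C5 and C6–C7. A single (5+2) cycloaddition joins 4-methyl-3-oxidopyrylium, released from its acetoxypyranone, to the C5=C6 bond of enantiopure (R)-4-silyloxy-3-methylcyclopent-2-enone (ring B). It closes ring A, builds the C6 quaternary carbon and fixes C4 and C6. The extra C7–O bond, alpha to C1, is later cut reductively, and C5, alpha to the C10 ketone, is then inverted to the trans fusion.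

Key step: step 6

Atom labels: ring A = C1 (C=O), C2 (C–CH3), C3 (=CH), C4 (CH–O), C5 (fusion CH), C6 (fusion C–CH3), C7 (CH2); ring B = C6, C8, C9, C10 (C(OH)-i-Pr), C5.
Faces: ring A is drawn flat with C1 to C7 running counter-clockwise, and "up" points to the viewer. The target has C4–O and H5 up, C6–CH3 and C10–OH down (C4 S, C5 S, C6 R, C10 R).
Assumption: the C2 centre of 13–16 (alpha to the C1 ketone, erased in step 13) forms as a mixture and is left unmarked. The acetal centres of 3 and 4 are racemic and vanish in 8.

Step 1
Reactants: 1 methyl 3-methylfuran-2-carboxylate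
Product: 2 (3-methylfuran-2-yl)methanol
Conditions: LiAlH4, Et2O, 0 °C
Reagents that add atoms: none
Why: Hydride reduction of the ester gives the primary furfuryl alcohol, the furan is inert to LiAlH4 and no stereocentre is formed.

Step 2
Reactants: 2 (3-methylfuran-2-yl)methanol
Product: 3 6-hydroxy-4-methyl-2H-pyran-3(6H)-one
Conditions: mCPBA, CH2Cl2, 0 °C to rt
Reagents that add atoms: mCPBA, O=C(OO)c1cccc(Cl)c1
Why: Achmatowicz oxidative ring expansion: oxidation of the furan gives the cis-enedione, whose carbinol oxygen closes onto the aldehyde carbon (future C4), so the furan methyl ends next to the ketone (future C2) and the hemiacetal centre is of no consequence.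

Step 3
Reactants: 3 6-hydroxy-4-methyl-2H-pyran-3(6H)-one
Product: 4 6-acetoxy-4-methyl-2H-pyran-3(6H)-one
Conditions: Ac2O, pyridine, DMAP (cat.), CH2Cl2, 0 °C
Reagents that add atoms: acetic anhydride, CC(=O)OC(C)=O
Why: O-Acetylation of the hemiacetal installs the leaving group for ylide release, and the weak base at 0 °C does not yet trigger that release.

Step 4
Reactants: 5 (R)-4-(tert-butyldimethylsilyloxy)cyclopent-2-en-1-one
Product: 6 (3R,4R)-4-(tert-butyldimethylsilyloxy)-3-methyl-1-(trimethylsilyloxy)cyclopent-1-ene
Conditions: MeMgBr, CuBr·SMe2 (10 mol %), TMSCl, DMPU, THF, −78 °C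
Reagents that add atoms: methylmagnesium bromide, C[Mg]Br; chlorotrimethylsilane, C[Si](C)(C)Cl
Why: Copper-catalysed conjugate addition with in situ silyl trapping: methyl enters C6 anti to the C8 silyloxy group (a centre erased in step 5), and immediate O-silylation fixes the C5=C10 enol ether and stops enolate equilibration and beta-elimination of the silyloxy group.

Step 5
Reactants: 6 (3R,4R)-4-(tert-butyldimethylsilyloxy)-3-methyl-1-(trimethylsilyloxy)cyclopent-1-ene
Product: 7 (R)-4-(tert-butyldimethylsilyloxy)-3-methylcyclopent-2-en-1-one
Conditions: Pd(OAc)2 (1.05 equiv), MeCN, rt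
Reagents that add atoms: none
Why: Saegusa–Ito oxidation: the divalent palladium enolate bound at C5 loses the C6 hydrogen by beta-hydride elimination, which gives the beta-methyl enone and zerovalent palladium while the C8 stereocentre is untouched.

Step 6
Reactants: 4 6-acetoxy-4-methyl-2H-pyran-3(6H)-one; 7 (R)-4-(tert-butyldimethylsilyloxy)-3-methylcyclopent-2-en-1-one
Product: 9 exo oxygen-bridged tricyclic dione bearing C8–OTBS, via 4-methyl-3-oxidopyrylium 8 (not isolated)
Conditions: 4 (3 equiv, added over 12 h), i-Pr2NEt, MeCN, 80 °C, 7 kept at about 1 M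
Reagents that add atoms: none
Why: The amine removes a C7 hydrogen of 4 and acetate leaves from C4, giving the planar betaine 8, which adds through C7 and C4 across C5=C6 of 7 in a concerted but asynchronous suprafacial six-electron process; this is the intermolecular 3-oxidopyrylium–enone (5+2) dipolar cycloaddition, here asked to build a quaternary carbon. Ring A, the seven-membered carbocycle, is closed by this intermolecular cycloaddition, both ring bonds C4–C5 and C6–C7 forming in the same event while the pyran oxygen becomes the C4–O–C7 bridge. Regiochemistry follows the polarity of both partners: the enolate-like C7 of 8 bonds to the electrophilic beta carbon C6 and the oxocarbenium-like C4 to the alpha carbon C5, as with acrylates and vinyl ketones. C6 and C5 are set by the face of 7 that is attacked, because the C8 silyloxy group next to C6 blocks its own face, and suprafacial addition makes H5 and the C6 methyl cis. C4 and C7 are set relative to them by the exo orientation, with ring B on the side of the bridging oxygen and only H5 and the C6 methyl under the C1–C3 arm; this keeps C8, C9 and C10 away from the methyl-bearing arm but rests on sterics alone, so the isomers are separated by chromatography. Ylide dimerisation, the main competitor with so hindered an alkene, is held back by keeping 8 dilute and 7 concentrated, and the hindered amine spares the beta-silyloxy ketone and the C5 hydrogen next to the bridge.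

Step 7
Reactants: 9 exo oxygen-bridged tricyclic dione bearing C8–OTBS
Product: 10 bridged tricyclic dione bearing C8–OH
Conditions: HF·pyridine, THF, 0 °C to rt
Reagents that add atoms: none
Why: Fluoride desilylation in an acidic medium frees the C8 alcohol without forming an enolate, so neither the beta-hydroxy ketone nor the bridge (beta to C10) eliminates.

Step 8
Reactants: 10 bridged tricyclic dione bearing C8–OH
Product: 11 C8 O-phenyl thionocarbonate of the bridged dione
Conditions: PhOC(S)Cl, pyridine, DMAP (cat.), CH2Cl2, 0 °C to rt
Reagents that add atoms: O-phenyl chlorothionoformate, ClC(=S)Oc1ccccc1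
Why: Thioacylation of the secondary alcohol on the convex face of ring B prepares the Barton–McCombie step, and the weak base at or below rt keeps E1cB loss of the new ester slow.

Step 9
Reactants: 11 C8 O-phenyl thionocarbonate of the bridged dione
Product: 12 bridged tricyclic dione with C8 as CH2
Conditions: Bu3SnH, AIBN (cat.), toluene, 90 °C
Reagents that add atoms: none
Why: Barton–McCombie deoxygenation: the stannyl radical adds to C=S far faster than to the enone, the secondary C8 radical is released and takes hydrogen from the stannane, and C8 ceases to be a stereocentre after having done its directing work.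

Step 10
Reactants: 12 bridged tricyclic dione with C8 as CH2
Product: 13 bridged C3 phenylthio diketone
Conditions: PhSH, Et3N (cat.), CH2Cl2, 0 °C to rt
Reagents that add atoms: thiophenol, Sc1ccccc1
Why: Thia-Michael addition from the convex face of the enone arm (syn to the oxygen bridge, sulfur up at C3) removes C2=C3 for the moment, so that electron transfer in step 11 can expel only the alpha C7–O bond and not, vinylogously through the enone, the C4–O bond that must stay.

Step 11
Reactants: 13 bridged C3 phenylthio diketone
Product: 14 cis-fused C4 hydroxy C3 phenylthio hydroazulenedione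
Conditions: SmI2 (2.2 equiv), THF–MeOH, −78 °C
Reagents that add atoms: none
Why: SmI2 reduction of an alpha-alkoxy ketone: two single-electron transfers to the C1 carbonyl expel the C7–O bond as the C4 alkoxide and methanol protonates the samarium enolate at C7, while the unactivated C10 ketone and the sulfide do not react at −78 °C and C4 keeps its configuration because its C–O bond is never broken.

Step 12
Reactants: 14 cis-fused C4 hydroxy C3 phenylthio hydroazulenedione
Product: 15 C4 triethylsilyl ether of 14
Conditions: TESCl, imidazole, DMF, 0 °C to rt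
Reagents that add atoms: chlorotriethylsilane, CC[Si](CC)(CC)Cl
Why: Silyl ether protection of the C4 alcohol (drawn out of any C1 hemiketal form) blocks retro-aldol cleavage of C4–C5 before base is applied, and imidazole is too weak to enolise either ketone.

Step 13
Reactants: 15 C4 triethylsilyl ether of 14
Product: 18 trans-fused C4 silyloxy enone ketone, via sulfone 16 (not isolated), via cis-fused enone 17 (not isolated)
Conditions: mCPBA (2.1 equiv), CH2Cl2, −20 to 0 °C; then DBU (5 equiv), rt
Reagents that add atoms: none
Why: Sulfide-to-sulfone oxidation, E1cB loss of sulfinate from the C1 enolate (which restores C2=C3) and base equilibration through the C10 enolate place H5 up and trans to the C6 methyl, because the flat C7–C1–C2–C3–C4 segment forces a large torsion about C5–C6 that only a trans-fused cyclopentanone fits, with C4–O, C8 and C10 all pseudo-equatorial, and reprotonation is much faster than expulsion of the poor silanolate leaving group.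

Step 14
Reactants: 18 trans-fused C4 silyloxy enone ketone
Product: 20 (3R,3aS,4S,8aR)-3,4-dihydroxy-3-isopropyl-6,8a-dimethyl-octahydroazulen-7-one diol, via triethylsilyl ether 19 (not isolated)
Conditions: i-PrMgCl (1.3 equiv), CeCl3, THF, −78 °C; then 1 M HCl, 0 °C
Reagents that add atoms: isopropylmagnesium chloride, CC(C)[Mg]Cl
Why: Organocerium 1,2-addition, which suppresses enolisation and hydride transfer, takes place at the non-conjugated and more electrophilic C10 ketone rather than at the vinylogously deactivated C1 flanked by the C2 methyl and the neopentyl C7, the reagent approaches from the upper face anti to the axial C6 methyl so that C10–OH ends down, and the acidic work-up removes the triethylsilyl group.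

Step 15
Reactants: 21 p-coumaric acid
Product: 23 (E)-3-[4-(tert-butyldimethylsilyloxy)phenyl]acrylic acid, via bis-silyl derivative 22 (not isolated)
Conditions: TBSCl (2.4 equiv), imidazole, DMF, rt; then THF–H2O–AcOH, rt
Reagents that add atoms: tert-butyldimethylsilyl chloride, CC(C)(C)[Si](C)(C)Cl
Why: Exhaustive silylation followed by selective hydrolysis of the labile silyl ester masks the phenol so that it cannot compete as a nucleophile in the esterification, and the E alkene is not touched.

Step 16
Reactants: 20 hydroazulenone diol; 23 (E)-3-[4-(tert-butyldimethylsilyloxy)phenyl]acrylic acid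
Product: 24 C4 ester of 20 carrying the silylated coumaroyl group
Conditions: DCC, DMAP, CH2Cl2, 0 °C to rt
Reagents that add atoms: none
Why: Steglich esterification acylates the secondary C4 alcohol with retention (the C4–O bond is not broken) and leaves the tertiary C10 alcohol untouched for steric reasons.

Step 17
Reactants: 24 C4 ester of 20 carrying the silylated coumaroyl group
Product: 25 target CNP0310968.1
Conditions: HF·pyridine, THF, 0 °C to rt
Reagents that add atoms: none
Why: Fluoride cleavage of the aryl silyl ether under non-basic conditions frees the phenol without ester cleavage, acyl shift or dehydration of the tertiary alcohol.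

Compound list
1 | methyl 3-methylfuran-2-carboxylate | COC(=O)c1occc1C | starting material
2 | (3-methylfuran-2-yl)methanol | OCc1occc1C | intermediate
3 | 6-hydroxy-4-methyl-2H-pyran-3(6H)-one (racemic hemiacetal) | CC1=CC(O)OCC1=O | intermediate
4 | 6-acetoxy-4-methyl-2H-pyran-3(6H)-one (racemic) | CC1=CC(OC(C)=O)OCC1=O | intermediate
5 | (R)-4-(tert-butyldimethylsilyloxy)cyclopent-2-en-1-one | O=C1C=C[C@H](O[Si](C)(C)C(C)(C)C)C1 | starting material
6 | (3R,4R)-4-(tert-butyldimethylsilyloxy)-3-methyl-1-(trimethylsilyloxy)cyclopent-1-ene (methyl trans to OTBS) | C[C@@H]1C=C(O[Si](C)(C)C)C[C@H]1O[Si](C)(C)C(C)(C)C | intermediate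
7 | (R)-4-(tert-butyldimethylsilyloxy)-3-methylcyclopent-2-en-1-one | CC1=CC(=O)C[C@H]1O[Si](C)(C)C(C)(C)C | intermediate
8 | 4-methyl-3-oxidopyrylium | Cc1cc[o+]cc1[O-] | intermediate
9 | exo (5+2) adduct: ring A as 8-oxabicyclo[3.2.1]oct-3-en-2-one (oxygen bridging C4 and C7, up) cis-fused to ring B; C8 and C10 up, H5 and C6–CH3 down, C8–OTBS down (cis to C6–CH3); ketones at C1 and C10 | CC1=C[C@@H]2O[C@H](C1=O)[C@@]3(C)[C@H](O[Si](C)(C)C(C)(C)C)CC(=O)[C@@H]23 | intermediate
10 | C8 alcohol of 9 (same configuration) | CC1=C[C@@H]2O[C@H](C1=O)[C@@]3(C)[C@H](O)CC(=O)[C@@H]23 | intermediate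
11 | C8 O-phenyl thionocarbonate of 10 | CC1=C[C@@H]2O[C@H](C1=O)[C@@]3(C)[C@H](OC(=S)Oc4ccccc4)CC(=O)[C@@H]23 | intermediate
12 | bridged tricyclic dione, C8 = CH2 (bridge, C8, C10 up; H5, C6–CH3 down) | CC1=C[C@@H]2O[C@H](C1=O)[C@@]3(C)CCC(=O)[C@@H]23 | intermediate
13 | thiophenol adduct of 12: C3–SPh up, C2 epimers | CC1[C@H](Sc4ccccc4)[C@@H]2O[C@H](C1=O)[C@@]3(C)CCC(=O)[C@@H]23 | intermediate
14 | cis-fused hydroazulene-1,10-dione: C4–OH up, C3–SPh up, H5 down, C6–CH3 down, C7 = CH2 | CC1[C@H](Sc3ccccc3)[C@H](O)[C@H]2[C@](C)(CCC2=O)CC1=O | intermediate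
15 | C4 triethylsilyl ether of 14 | CC1[C@H](Sc3ccccc3)[C@H](O[Si](CC)(CC)CC)[C@H]2[C@](C)(CCC2=O)CC1=O | intermediate
16 | C3 phenyl sulfone of 15 | CC1[C@H](S(=O)(=O)c3ccccc3)[C@H](O[Si](CC)(CC)CC)[C@H]2[C@](C)(CCC2=O)CC1=O | intermediate
17 | cis-fused enone ketone: C2=C3, C4–OTES up, H5 down, C6–CH3 down | CC1=C[C@H](O[Si](CC)(CC)CC)[C@H]2[C@](C)(CCC2=O)CC1=O | intermediate
18 | trans-fused enone ketone: C4–OTES up, H5 up, C6–CH3 down | CC1=C[C@H](O[Si](CC)(CC)CC)[C@@H]2[C@](C)(CCC2=O)CC1=O | intermediate
19 | C10 isopropyl carbinol of 18 (C10–OH down, isopropyl up), C4–OTES | CC1=C[C@H](O[Si](CC)(CC)CC)[C@@H]2[C@](C)(CC[C@@]2(O)C(C)C)CC1=O | intermediate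
20 | (3R,3aS,4S,8aR)-3,4-dihydroxy-3-isopropyl-6,8a-dimethyl-1,2,3,3a,4,7,8,8a-octahydroazulen-7-one | CC1=C[C@H](O)[C@@H]2[C@](C)(CC[C@@]2(O)C(C)C)CC1=O | intermediate
21 | p-coumaric acid | OC(=O)/C=C/c1ccc(O)cc1 | starting material
22 | tert-butyldimethylsilyl (E)-3-[4-(tert-butyldimethylsilyloxy)phenyl]acrylate | CC(C)(C)[Si](C)(C)OC(=O)/C=C/c1ccc(O[Si](C)(C)C(C)(C)C)cc1 | intermediate
23 | (E)-3-[4-(tert-butyldimethylsilyloxy)phenyl]acrylic acid | OC(=O)/C=C/c1ccc(O[Si](C)(C)C(C)(C)C)cc1 | intermediate
24 | C4 (E)-4-(tert-butyldimethylsilyloxy)cinnamate of 20 | CC1=C[C@H](OC(=O)/C=C/c3ccc(O[Si](C)(C)C(C)(C)C)cc3)[C@@H]2[C@](C)(CC[C@@]2(O)C(C)C)CC1=O | intermediate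
25 | (3R,3aS,4S,8aR)-3-hydroxy-3-isopropyl-6,8a-dimethyl-7-oxo-1,2,3,3a,4,7,8,8a-octahydroazulen-4-yl (E)-3-(4-hydroxyphenyl)acrylate | CC1=C[C@H](OC(=O)/C=C/c2ccc(O)cc2)[C@@H]2[C@](C)(CC[C@@]2(O)C(C)C)CC1=O | target

Total step count: 17. Longest linear sequence: 14 (steps 1–3, 6–14, 16, 17).

Steps most likely to fail

1. Step 6. Self-dimerisation of the ylide may outrun addition to the hindered trisubstituted alkene. Discrimination between the exo and endo orientations may be weak. Prolonged heating with base may also cause loss of silanol from the enone or the adduct.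
 - Fallback: give up substrate control and use the alkene as the medium. This sets out from 4, which is added slowly with i-Pr2NEt to neat, cheap commercial 3-methylcyclopent-2-en-1-one (CC1=CC(=O)CC1) at 80 °C.
 - The large excess of alkene competes better with dimerisation, and there is no base-labile silyloxy group.
 - The exo adduct forms directly as racemic 12, that is 12 together with the enantiomer of the bridged dione F1.
 - The two are separated by preparative chromatography on a chiral stationary phase. The route is rejoined at 12, and steps 4, 5 and 7–9 fall away.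

2. Step 13. The cis-to-trans equilibration may stop short or lie on the wrong side. Triethylsilanol may be lost by E1cB from the C10 enolate. The enone double bond may also migrate toward C4.
 - Fallback: kinetic protonation without a free enolate, setting out from 15.
 - Equilibrating silylation (TMSI, hexamethyldisilazane, CH2Cl2, −20 °C to rt) converts both ketones into their more substituted enol ethers, the bis(trimethylsilyl enol ether) F2 (C1=C2 and C5=C10).
 - Methanolysis with catalytic PPTS at −20 °C protonates C5 on the face away from the C6 methyl. This gives the trans-fused phenylthio diketone F3, and any less substituted enol ether simply returns 15.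
 - Oxidation with mCPBA gives the trans-fused phenylsulfonyl diketone F4. Elimination with Et3N at 0 °C, a base too weak to touch C5, leads back to 18.

3. Step 14. There may be competing 1,2-addition at the C1 enone. The branched reagent may enolise or reduce C10. Attack may also come from the lower face.
 - Fallback: transient masking of the enone, setting out from 18.
 - PPh3 and TMSOTf (CH2Cl2, 0 °C) add across the enone only and give the phosphonium silyl enol ether triflate F5, in which C1 is no longer a carbonyl.
 - i-PrMgCl (THF, −78 °C) then meets a single ketone and gives the phosphonium tertiary alcohol F6.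
 - TBAF in the work-up removes both silyl groups and expels PPh3, which restores the enone. The route is rejoined at 20.

Further compounds
F1 | step 6 | enantiomer of bridged dione 12 | CC1=C[C@H]2O[C@@H](C1=O)[C@]3(C)CCC(=O)[C@H]23
F2 | step 13 | bis(trimethylsilyl enol ether) of 15 (C1=C2 and C5=C10) | CC1=C(O[Si](C)(C)C)C[C@@]2(C)CCC(O[Si](C)(C)C)=C2[C@@H](O[Si](CC)(CC)CC)[C@H]1Sc3ccccc3
F3 | step 13 | trans-fused phenylthio diketone (C5 epimer of 15) | CC1[C@H](Sc3ccccc3)[C@H](O[Si](CC)(CC)CC)[C@@H]2[C@](C)(CCC2=O)CC1=O
F4 | step 13 | trans-fused phenylsulfonyl diketone (C5 epimer of 16) | CC1[C@H](S(=O)(=O)c3ccccc3)[C@H](O[Si](CC)(CC)CC)[C@@H]2[C@](C)(CCC2=O)CC1=O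
F5 | step 14 | C3 triphenylphosphonio C1 trimethylsilyl enol ether triflate of 18 | CC1=C(O[Si](C)(C)C)C[C@@]2(C)CCC(=O)[C@@H]2[C@@H](O[Si](CC)(CC)CC)C1[P+](c3ccccc3)(c4ccccc4)c5ccccc5.[O-]S(=O)(=O)C(F)(F)F
F6 | step 14 | C10 isopropyl carbinol of F5 | CC1=C(O[Si](C)(C)C)C[C@@]2(C)CC[C@@](O)(C(C)C)[C@@H]2[C@@H](O[Si](CC)(CC)CC)C1[P+](c3ccccc3)(c4ccccc4)c5ccccc5.[O-]S(=O)(=O)C(F)(F)F
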